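**Plan**

1. Labels: C10 is the quaternary carbon (CH3 and ester chain C1–C3), C5 the CH bearing isopropenyl (C4), C6 the CH2, C7 the ring ketone, C8/C9 the fusion carbons, and C11–C14 the quinone ring C (C12 OH, C13 isopropyl, C14 beside C8). Ring B is C5–C10.
2. Enabling feature: rings B and C together are a naphthalene at a lower oxidation level. C10–C5 is the 1,2-bond of a 1-naphthyl oxazoline, the C7 ketone is its 4-methoxy group (an enol ether after dearomatisation), and the hydroxyquinone is a 5,7-dimethoxy-6-isopropyl arene.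
3. Cuts, in retrosynthetic order: ring C oxidation and ester/methyl adjustments, then C4–C5 and C10–C1 together (isopropenyllithium and a 3-silyloxypropyl iodide across C5=C10 of oxazoline 21), then ring B at C7–C8 (Friedel–Crafts), C5–C10 (Michael) and C9–C10 (aryl–CH2 coupling).
4. Forward: ring C comes from 1,3-dimethoxybenzene. Ring B is closed (step 6), aromatised (step 7) and dearomatised again with both carbon substituents (step 11). The oxazoline carbon then becomes the C10 methyl (steps 12–13), the chain end the methyl ester (steps 14–15) and ring C the hydroxyquinone (steps 16–18).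
5. Stereochemistry: C5 is set by the (R)-tert-butyl oxazoline made from (R)-tert-leucinol, and C10 by alkylation anti to the new isopropenyl group. Neither centre can epimerise later (C10 is quaternary, C5 is β to the ketone).

Key step: step 11

Assumption: the nitrogen-bound lithium reagent is taken to enter C5 from the face opposite the tert-butyl group in the s-cis N=C–C10=C5 conformer, which for the (R)-oxazoline gives the (5S) centre of the target; if the sense were the reverse, (S)-tert-leucinol would be used with no other change.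

**Route**

Step 1
Reactants: 1 1,3-dimethoxybenzene; 2 acetone
Product: 4 2-(2,6-dimethoxyphenyl)propan-2-ol, via 2,6-dimethoxyphenyllithium 3 (not isolated)
Conditions: n-BuLi, THF, 0 °C to rt; then 2, −78 °C to rt; H2O
Reagents that add atoms: none
Why: Directed ortho-metalation puts lithium on the carbon flanked by both methoxy groups and the aryllithium undergoes 1,2-addition to the ketone.

Step 2
Reactants: 4 2-(2,6-dimethoxyphenyl)propan-2-ol
Product: 5 2-isopropyl-1,3-dimethoxybenzene
Conditions: Et3SiH, CF3CO2H, CH2Cl2, 0 °C to rt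
Reagents that add atoms: none
Why: Ionic hydrogenation, in which the benzylic cation stabilised by two ortho methoxy groups is reduced by the silane.

Step 3
Reactants: 5 2-isopropyl-1,3-dimethoxybenzene
Product: 6 2-(4-isopropyl-3,5-dimethoxyphenyl)-4,4,5,5-tetramethyl-1,3,2-dioxaborolane
Conditions: [Ir(OMe)(cod)]2 (cat.), 4,4′-di-tert-butyl-2,2′-bipyridine (cat.), B2pin2, THF, 80 °C
Reagents that add atoms: bis(pinacolato)diboron, CC1(C)OB(OC1(C)C)B1OC(C)(C)C(C)(C)O1
Why: Sterically governed iridium-catalysed C–H borylation goes to the only ring C–H that has no ortho substituent, para to the isopropyl group.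

Step 4
Reactants: 6 2-(4-isopropyl-3,5-dimethoxyphenyl)-4,4,5,5-tetramethyl-1,3,2-dioxaborolane; 7 methyl bromoacetate
Product: 8 methyl 2-(4-isopropyl-3,5-dimethoxyphenyl)acetate
Conditions: Pd(OAc)2 (cat.), tri(1-naphthyl)phosphine (cat.), K3PO4, THF/H2O, 40 °C
Reagents that add atoms: none
Why: Suzuki–Miyaura-type coupling of an arylboronate with an α-bromo ester, in which zerovalent palladium inserts into the C–Br bond and the resulting palladium enolate is arylated.

Step 5
Reactants: 8 methyl 2-(4-isopropyl-3,5-dimethoxyphenyl)acetate; 9 tert-butyl acrylate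
Product: 11 5-tert-butyl 1-methyl 2-(4-isopropyl-3,5-dimethoxyphenyl)pentanedioate (racemic), via lithium ester enolate 10 (not isolated)
Conditions: LiN(SiMe3)2, THF, −78 °C; then 9, −78 °C; AcOH
Reagents that add atoms: none
Why: Michael addition of the benzylic ester enolate to the acrylate at low temperature should stop at the mono-adduct, since the new non-stabilised enolate is quenched before it adds again.

Step 6
Reactants: 11 5-tert-butyl 1-methyl 2-(4-isopropyl-3,5-dimethoxyphenyl)pentanedioate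
Product: 13 methyl 6-isopropyl-5,7-dimethoxy-4-oxo-1,2,3,4-tetrahydronaphthalene-1-carboxylate (racemic), via glutaric monoacid 12 (not isolated)
Conditions: CF3CO2H, CH2Cl2, rt; then (CF3CO)2O, 0 °C to rt
Reagents that add atoms: none
Why: Acidolysis frees only the tert-butyl ester, and the mixed trifluoroacetic anhydride then closes ring B by intramolecular Friedel–Crafts acylation at the position ortho and para to the two methoxy groups (both ortho positions are equivalent).

Step 7
Reactants: 13 methyl 6-isopropyl-5,7-dimethoxy-4-oxo-1,2,3,4-tetrahydronaphthalene-1-carboxylate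
Product: 15 methyl 4-hydroxy-6-isopropyl-5,7-dimethoxy-1-naphthoate, via 3-bromo ketone 14 (not isolated)
Conditions: PhNMe3Br3, THF, 0 °C to rt; then LiBr, Li2CO3, DMF, 120 °C
Reagents that add atoms: none
Why: α-Bromination of the aryl ketone followed by dehydrobromination gives a dienone that tautomerises to the naphthol, because its C1–H is benzylic and α to the ester.

Step 8
Reactants: 15 methyl 4-hydroxy-6-isopropyl-5,7-dimethoxy-1-naphthoate
Product: 16 methyl 6-isopropyl-4,5,7-trimethoxy-1-naphthoate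
Conditions: MeI, K2CO3, DMF, rt
Reagents that add atoms: iodomethane, CI
Why: Williamson O-methylation of the naphthoxide.

Step 9
Reactants: 16 methyl 6-isopropyl-4,5,7-trimethoxy-1-naphthoate
Product: 17 6-isopropyl-4,5,7-trimethoxy-1-naphthoic acid
Conditions: LiOH, THF/MeOH/H2O, 60 °C; then 1 M HCl
Reagents that add atoms: lithium hydroxide, [Li+].[OH-]
Why: Saponification of the aryl methyl ester by acyl–oxygen cleavage.

Step 10
Reactants: 17 6-isopropyl-4,5,7-trimethoxy-1-naphthoic acid; 18 (R)-tert-leucinol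
Product: 21 (R)-4-tert-butyl-2-(6-isopropyl-4,5,7-trimethoxynaphthalen-1-yl)-4,5-dihydrooxazole, via naphthoyl chloride 19 (not isolated), via hydroxy amide 20 (not isolated)
Conditions: (COCl)2, DMF (cat.), CH2Cl2, 0 °C to rt; evaporate; 18, Et3N, CH2Cl2, 0 °C to rt; then MsCl, Et3N, 0 to 40 °C
Reagents that add atoms: none
Why: Amide formation through the acid chloride and cyclodehydration through the O-mesylate (5-exo-tet attack of the amide oxygen) give the oxazoline without touching the auxiliary stereocentre.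

Step 11
Reactants: 21 (R)-4-tert-butyl-2-(6-isopropyl-4,5,7-trimethoxynaphthalen-1-yl)-4,5-dihydrooxazole; 22 2-bromopropene; 23 tert-butyl(3-iodopropoxy)dimethylsilane
Product: 26 (4R)-4-tert-butyl-2-[(1R,2S)-1-[3-(tert-butyldimethylsilyloxy)propyl]-6-isopropyl-4,5,7-trimethoxy-2-(prop-1-en-2-yl)-1,2-dihydronaphthalen-1-yl]-4,5-dihydrooxazole, via isopropenyllithium 24 (not isolated), via lithium aza-enolate 25 (not isolated)
Conditions: 22, t-BuLi (2 equiv per 22), Et2O, −78 °C; then 21, THF, −78 to −40 °C; then 23, DMPU, −78 °C to rt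
Reagents that add atoms: none
Why: Isopropenyllithium binds the oxazoline nitrogen in the s-cis N=C–C10=C5 conformer and is delivered to C5, which dearomatises ring B to a lithium aza-enolate that the primary iodide alkylates at C10 by SN2, so C4–C5 and C10–C1 form in one flask. The closest known reaction type is the tandem organolithium addition–alkylation of chiral 1-naphthyl oxazolines; the 4-methoxy, electron-rich member used here is an untested substrate of that class. No ring is closed. The C5 centre is controlled by the tert-butyl group of the (R)-oxazoline, which blocks one face of the chelated reagent, and the C10 centre by the new isopropenyl group, which sends the iodide to the opposite face of the planar aza-enolate, so the chain ends trans and the oxazoline carbon cis to isopropenyl. The step needs conjugate addition at C5 in preference to attack at C=N, ortho-lithiation or methoxy displacement. This is secured by the hindered, weakly electrophilic oxazoline carbon, by nitrogen-directed delivery to C5 as the only position conjugated to C=N, by the absence of an ortho methoxy group, and by ring C staying aromatic.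

Step 12
Reactants: 26 (4R)-4-tert-butyl-2-[(1R,2S)-1-[3-(tert-butyldimethylsilyloxy)propyl]-6-isopropyl-4,5,7-trimethoxy-2-(prop-1-en-2-yl)-1,2-dihydronaphthalen-1-yl]-4,5-dihydrooxazole
Product: 30 (1R,2S)-2′-hydroxy-6-isopropyl-5,7-dimethoxy-2-(prop-1-en-2-yl)-2,3-dihydro-4H-spiro[naphthalene-1,3′-oxan]-4-one (anomer mixture), via N-methyloxazolinium triflate 27 (not isolated), via N-methyloxazolidine 28 (not isolated), via hydroxy keto aldehyde 29 (not isolated)
Conditions: MeOTf, CH2Cl2, 0 °C to rt; then NaBH4, THF/MeOH, 0 °C; then 1 M HCl, THF, rt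
Reagents that add atoms: water, O
Why: N-Methylation makes the oxazoline reducible by hydride to an N,O-acetal, and aqueous acid then hydrolyses this to the aldehyde, the aryl enol ether to the C7 ketone and the primary silyl ether to the alcohol, which closes onto the aldehyde as a six-membered lactol while C5 and C10 stay untouched.

Step 13
Reactants: 30 (1R,2S)-2′-hydroxy-6-isopropyl-5,7-dimethoxy-2-(prop-1-en-2-yl)-2,3-dihydro-4H-spiro[naphthalene-1,3′-oxan]-4-one
Product: 32 (3S,4S)-4-(3-hydroxypropyl)-7-isopropyl-6,8-dimethoxy-4-methyl-3-(prop-1-en-2-yl)-3,4-dihydronaphthalen-1(2H)-one, via tosylhydrazone 31 (not isolated)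
Conditions: TsNHNH2, EtOH, 50 °C; evaporate; catecholborane, CHCl3, 0 °C to rt; then NaOAc·3H2O, reflux
Reagents that add atoms: none
Why: The lactol opens to the aldehyde, which should condense with tosylhydrazide far faster than the hindered, electron-rich aryl ketone, and hydroboration of the C=N bond followed by acetate-induced loss of sulfinate and dinitrogen (Kabalka reduction) leaves the C10 methyl group.

Step 14
Reactants: 32 (3S,4S)-4-(3-hydroxypropyl)-7-isopropyl-6,8-dimethoxy-4-methyl-3-(prop-1-en-2-yl)-3,4-dihydronaphthalen-1(2H)-one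
Product: 34 3-[(1S,2S)-6-isopropyl-5,7-dimethoxy-1-methyl-4-oxo-2-(prop-1-en-2-yl)-1,2,3,4-tetrahydronaphthalen-1-yl]propanoic acid, via keto aldehyde 33 (not isolated)
Conditions: TEMPO (cat.), PhI(OAc)2, MeCN/H2O, rt
Reagents that add atoms: water, O
Why: Oxoammonium-mediated oxidation takes the primary alcohol to the aldehyde and, through its hydrate, to the acid under conditions that leave the alkene, the ketone and the aryl ethers alone.

Step 15
Reactants: 34 3-[(1S,2S)-6-isopropyl-5,7-dimethoxy-1-methyl-4-oxo-2-(prop-1-en-2-yl)-1,2,3,4-tetrahydronaphthalen-1-yl]propanoic acid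
Product: 35 methyl 3-[(1S,2S)-6-isopropyl-5,7-dimethoxy-1-methyl-4-oxo-2-(prop-1-en-2-yl)-1,2,3,4-tetrahydronaphthalen-1-yl]propanoate
Conditions: MeI, K2CO3, DMF, rt
Reagents that add atoms: iodomethane, CI
Why: SN2 O-alkylation of the carboxylate, with carbonate too weak to enolise the ketone.

Step 16
Reactants: 35 methyl 3-[(1S,2S)-6-isopropyl-5,7-dimethoxy-1-methyl-4-oxo-2-(prop-1-en-2-yl)-1,2,3,4-tetrahydronaphthalen-1-yl]propanoate
Product: 36 methyl 3-[(1S,2S)-5-hydroxy-6-isopropyl-7-methoxy-1-methyl-4-oxo-2-(prop-1-en-2-yl)-1,2,3,4-tetrahydronaphthalen-1-yl]propanoate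
Conditions: BCl3, CH2Cl2, −78 to 0 °C; then H2O
Reagents that add atoms: none
Why: Chelation of boron between the C7 carbonyl and the peri methoxy oxygen directs Lewis-acid ether cleavage to C14 only.

Step 17
Reactants: 36 methyl 3-[(1S,2S)-5-hydroxy-6-isopropyl-7-methoxy-1-methyl-4-oxo-2-(prop-1-en-2-yl)-1,2,3,4-tetrahydronaphthalen-1-yl]propanoate
Product: 37 methyl 3-[(1S,2S)-6-isopropyl-7-methoxy-1-methyl-4,5,8-trioxo-2-(prop-1-en-2-yl)-1,2,3,4,5,8-hexahydronaphthalen-1-yl]propanoate
Conditions: (KSO3)2NO, KH2PO4, acetone/H2O, rt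
Reagents that add atoms: potassium nitrosodisulfonate, [K+].[K+].[O]N(S(=O)(=O)[O-])S(=O)(=O)[O-]
Why: Teuber oxidation, in which the phenoxyl radical is trapped at the free para carbon C11 by a second nitroxide and collapses to the para-quinone.

Step 18
Reactants: 37 methyl 3-[(1S,2S)-6-isopropyl-7-methoxy-1-methyl-4,5,8-trioxo-2-(prop-1-en-2-yl)-1,2,3,4,5,8-hexahydronaphthalen-1-yl]propanoate
Product: 38 methyl 3-[(1S,2S)-7-hydroxy-6-isopropyl-1-methyl-4,5,8-trioxo-2-(prop-1-en-2-yl)-1,2,3,4,5,8-hexahydronaphthalen-1-yl]propanoate (CNP0308749.1)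
Conditions: BCl3, CH2Cl2, −78 to −20 °C; then H2O
Reagents that add atoms: none
Why: The methoxyquinone is a vinylogous ester that loses its methyl group to chloride once boron coordinates the quinone carbonyl next to it, whereas the saturated methyl ester has no such activation and should survive this Lewis-acid demethylation.

**Compound list**

1 | 1,3-dimethoxybenzene | COc1cccc(OC)c1 | starting material
2 | acetone | CC(C)=O | starting material
3 | 2,6-dimethoxyphenyllithium | [Li]c1c(OC)cccc1OC | intermediate (not isolated)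
4 | 2-(2,6-dimethoxyphenyl)propan-2-ol | COc1cccc(OC)c1C(C)(C)O | intermediate
5 | 2-isopropyl-1,3-dimethoxybenzene | COc1cccc(OC)c1C(C)C | intermediate
6 | 2-(4-isopropyl-3,5-dimethoxyphenyl)-4,4,5,5-tetramethyl-1,3,2-dioxaborolane | COc1cc(B2OC(C)(C)C(C)(C)O2)cc(OC)c1C(C)C | intermediate
7 | methyl bromoacetate | COC(=O)CBr | starting material
8 | methyl 2-(4-isopropyl-3,5-dimethoxyphenyl)acetate | COC(=O)Cc1cc(OC)c(C(C)C)c(OC)c1 | intermediate
9 | tert-butyl acrylate | C=CC(=O)OC(C)(C)C | starting material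
10 | lithium enolate of methyl 2-(4-isopropyl-3,5-dimethoxyphenyl)acetate | COC(O[Li])=Cc1cc(OC)c(C(C)C)c(OC)c1 | intermediate (not isolated)
11 | 5-tert-butyl 1-methyl 2-(4-isopropyl-3,5-dimethoxyphenyl)pentanedioate (racemic) | COC(=O)C(CCC(=O)OC(C)(C)C)c1cc(OC)c(C(C)C)c(OC)c1 | intermediate
12 | 4-(4-isopropyl-3,5-dimethoxyphenyl)-5-methoxy-5-oxopentanoic acid (racemic) | COC(=O)C(CCC(=O)O)c1cc(OC)c(C(C)C)c(OC)c1 | intermediate (not isolated)
13 | methyl 6-isopropyl-5,7-dimethoxy-4-oxo-1,2,3,4-tetrahydronaphthalene-1-carboxylate (racemic) | COC(=O)C1CCC(=O)c2c(OC)c(C(C)C)c(OC)cc21 | intermediate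
14 | methyl 3-bromo-6-isopropyl-5,7-dimethoxy-4-oxo-1,2,3,4-tetrahydronaphthalene-1-carboxylate (diastereomer mixture) | COC(=O)C1CC(Br)C(=O)c2c(OC)c(C(C)C)c(OC)cc21 | intermediate (not isolated)
15 | methyl 4-hydroxy-6-isopropyl-5,7-dimethoxy-1-naphthoate | COC(=O)c1ccc(O)c2c(OC)c(C(C)C)c(OC)cc12 | intermediate
16 | methyl 6-isopropyl-4,5,7-trimethoxy-1-naphthoate | COC(=O)c1ccc(OC)c2c(OC)c(C(C)C)c(OC)cc12 | intermediate
17 | 6-isopropyl-4,5,7-trimethoxy-1-naphthoic acid | OC(=O)c1ccc(OC)c2c(OC)c(C(C)C)c(OC)cc12 | intermediate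
18 | (R)-tert-leucinol, (R)-2-amino-3,3-dimethylbutan-1-ol | N[C@H](C(C)(C)C)CO | starting material
19 | 6-isopropyl-4,5,7-trimethoxy-1-naphthoyl chloride | O=C(Cl)c1ccc(OC)c2c(OC)c(C(C)C)c(OC)cc12 | intermediate (not isolated)
20 | N-[(R)-1-hydroxy-3,3-dimethylbutan-2-yl]-6-isopropyl-4,5,7-trimethoxy-1-naphthamide | O=C(N[C@H](C(C)(C)C)CO)c1ccc(OC)c2c(OC)c(C(C)C)c(OC)cc12 | intermediate (not isolated)
21 | (R)-4-tert-butyl-2-(6-isopropyl-4,5,7-trimethoxynaphthalen-1-yl)-4,5-dihydrooxazole | COc1ccc(C2=N[C@H](C(C)(C)C)CO2)c2cc(OC)c(C(C)C)c(OC)c12 | intermediate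
22 | 2-bromopropene | C=C(C)Br | starting material
23 | tert-butyl(3-iodopropoxy)dimethylsilane | ICCCO[Si](C)(C)C(C)(C)C | starting material
24 | isopropenyllithium | [Li]C(C)=C | intermediate (not isolated)
25 | N-lithio (4R)-4-tert-butyl-2-[(2S)-6-isopropyl-4,5,7-trimethoxy-2-(prop-1-en-2-yl)naphthalen-1(2H)-ylidene]oxazolidine (lithium aza-enolate) | C=C(C)[C@@H]1C=C(OC)c2c(OC)c(C(C)C)c(OC)cc2C1=C3N([Li])[C@H](C(C)(C)C)CO3 | intermediate (not isolated)
26 | (4R)-4-tert-butyl-2-[(1R,2S)-1-[3-(tert-butyldimethylsilyloxy)propyl]-6-isopropyl-4,5,7-trimethoxy-2-(prop-1-en-2-yl)-1,2-dihydronaphthalen-1-yl]-4,5-dihydrooxazole | C=C(C)[C@@H]1C=C(OC)c2c(OC)c(C(C)C)c(OC)cc2[C@@]1(C3=N[C@H](C(C)(C)C)CO3)CCCO[Si](C)(C)C(C)(C)C | intermediate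
27 | N-methyloxazolinium triflate of 26 | C=C(C)[C@@H]1C=C(OC)c2c(OC)c(C(C)C)c(OC)cc2[C@@]1(C3=[N+](C)[C@H](C(C)(C)C)CO3)CCCO[Si](C)(C)C(C)(C)C.[O-]S(=O)(=O)C(F)(F)F | intermediate (not isolated)
28 | N-methyloxazolidine from 27 (C2′ epimers) | C=C(C)[C@@H]1C=C(OC)c2c(OC)c(C(C)C)c(OC)cc2[C@@]1(C3N(C)[C@H](C(C)(C)C)CO3)CCCO[Si](C)(C)C(C)(C)C | intermediate (not isolated)
29 | (1R,2S)-1-(3-hydroxypropyl)-6-isopropyl-5,7-dimethoxy-4-oxo-2-(prop-1-en-2-yl)-1,2,3,4-tetrahydronaphthalene-1-carbaldehyde | C=C(C)[C@@H]1CC(=O)c2c(OC)c(C(C)C)c(OC)cc2[C@@]1(C=O)CCCO | intermediate (not isolated)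
30 | (1R,2S)-2′-hydroxy-6-isopropyl-5,7-dimethoxy-2-(prop-1-en-2-yl)-2,3-dihydro-4H-spiro[naphthalene-1,3′-oxan]-4-one (lactol of 29, anomer mixture) | C=C(C)[C@@H]1CC(=O)c2c(OC)c(C(C)C)c(OC)cc2[C@@]1(C(O)OC3)CC3 | intermediate
31 | tosylhydrazone of 29 | C=C(C)[C@@H]1CC(=O)c2c(OC)c(C(C)C)c(OC)cc2[C@@]1(C=NNS(=O)(=O)c3ccc(C)cc3)CCCO | intermediate (not isolated)
32 | (3S,4S)-4-(3-hydroxypropyl)-7-isopropyl-6,8-dimethoxy-4-methyl-3-(prop-1-en-2-yl)-3,4-dihydronaphthalen-1(2H)-one | C=C(C)[C@@H]1CC(=O)c2c(OC)c(C(C)C)c(OC)cc2[C@@]1(C)CCCO | intermediate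
33 | 3-[(1S,2S)-6-isopropyl-5,7-dimethoxy-1-methyl-4-oxo-2-(prop-1-en-2-yl)-1,2,3,4-tetrahydronaphthalen-1-yl]propanal | C=C(C)[C@@H]1CC(=O)c2c(OC)c(C(C)C)c(OC)cc2[C@@]1(C)CCC=O | intermediate (not isolated)
34 | 3-[(1S,2S)-6-isopropyl-5,7-dimethoxy-1-methyl-4-oxo-2-(prop-1-en-2-yl)-1,2,3,4-tetrahydronaphthalen-1-yl]propanoic acid | C=C(C)[C@@H]1CC(=O)c2c(OC)c(C(C)C)c(OC)cc2[C@@]1(C)CCC(=O)O | intermediate
35 | methyl 3-[(1S,2S)-6-isopropyl-5,7-dimethoxy-1-methyl-4-oxo-2-(prop-1-en-2-yl)-1,2,3,4-tetrahydronaphthalen-1-yl]propanoate | C=C(C)[C@@H]1CC(=O)c2c(OC)c(C(C)C)c(OC)cc2[C@@]1(C)CCC(=O)OC | intermediate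
36 | methyl 3-[(1S,2S)-5-hydroxy-6-isopropyl-7-methoxy-1-methyl-4-oxo-2-(prop-1-en-2-yl)-1,2,3,4-tetrahydronaphthalen-1-yl]propanoate | C=C(C)[C@@H]1CC(=O)c2c(O)c(C(C)C)c(OC)cc2[C@@]1(C)CCC(=O)OC | intermediate
37 | methyl 3-[(1S,2S)-6-isopropyl-7-methoxy-1-methyl-4,5,8-trioxo-2-(prop-1-en-2-yl)-1,2,3,4,5,8-hexahydronaphthalen-1-yl]propanoate | C=C(C)[C@@H]1CC(=O)C2=C(C(=O)C(OC)=C(C(C)C)C2=O)[C@@]1(C)CCC(=O)OC | intermediate
38 | methyl 3-[(1S,2S)-7-hydroxy-6-isopropyl-1-methyl-4,5,8-trioxo-2-(prop-1-en-2-yl)-1,2,3,4,5,8-hexahydronaphthalen-1-yl]propanoate (CNP0308749.1) | C=C(C)[C@@H]1CC(=O)C2=C(C(=O)C(O)=C(C(C)C)C2=O)[C@@]1(C)CCC(=O)OC | target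

**Step count and risks**

Total step count: 18. Longest linear sequence: 18 steps (1 to 38); compounds 2, 7, 9, 18, 22 and 23 enter as bought materials.

Steps most likely to fail:

1. Step 11. The para methoxy group pushes electron density towards the oxazoline-bearing carbon, so conjugate addition may be slow and ortho-lithiation at C5 or incomplete conversion may compete. The facial bias, or the capture of the hindered aza-enolate by the iodide, may also be insufficient. The fallback sets out from acid 17 and returns at lactol 30; it changes the activating group to an ester and the source of asymmetry to an external ligand. The acid chloride 19 is esterified with lithium 2,6-di-tert-butyl-4-methoxyphenoxide to 2,6-di-tert-butyl-4-methoxyphenyl 6-isopropyl-4,5,7-trimethoxy-1-naphthoate F1, a stronger acceptor whose carbonyl group is shielded. Isopropenyllithium 24, complexed with threo-1,2-dimethoxy-1,2-diphenylethane (whichever enantiomer delivers 5S) in toluene at −78 °C, should add to C5, and the ester enolate is alkylated with 23 to the trans-1,2-disubstituted 1,2-dihydronaphthalene-1-carboxylate F2. LiAlH4 in THF at reflux should cleave the aryl ester to the neopentyl alcohol F3, and Dess–Martin periodinane with NaHCO3 should give the enol ether aldehyde F4. 1 M HCl in THF then unmasks the ketone and the alcohol to return 30.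

2. Step 13. Opening of the lactol and condensation at the neopentyl aldehyde may be slow enough for the C7 ketone to form a hydrazone or be reduced, or hydride transfer to the crowded hydrazone may stall. The fallback sets out from lactol 30 and returns at 32; it replaces the hydrazone–diazene path by a thioacetal and radical desulfurisation. Ethane-1,2-dithiol with Zn(OTf)2 in CH2Cl2 should convert the masked aldehyde selectively into the dithiolane (3S,4R)-4-(1,3-dithiolan-2-yl)-4-(3-hydroxypropyl)-7-isopropyl-6,8-dimethoxy-3-(prop-1-en-2-yl)-3,4-dihydronaphthalen-1(2H)-one F5. Bu3SnH with AIBN in toluene at reflux then removes both C–S bonds, with fast hydrogen transfer from the stannane outrunning any aryl shift of the neopentyl radical, to give 32.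

3. Step 17. The phenol is locked in a hydrogen bond to the C7 carbonyl and its para carbon lies next to the quaternary centre, so hydrogen abstraction or para trapping by the nitroxide may be too slow, or oxidation may go astray. The fallback sets out from ester 35 and returns at target 38, replacing steps 16–18. BCl3 with n-Bu4NI in CH2Cl2 (−78 to 0 °C) should cleave both aryl methyl ethers to the resorcinol methyl 3-[(1S,2S)-5,7-dihydroxy-6-isopropyl-1-methyl-4-oxo-2-(prop-1-en-2-yl)-1,2,3,4-tetrahydronaphthalen-1-yl]propanoate F6. This much more electron-rich ring is then oxidised at C11 with O2 and Co(salen) [N,N′-bis(salicylidene)ethylenediaminocobalt] in DMF, giving the hydroxyquinone 38 directly.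

Further compounds
F1 | step 11 | 2,6-di-tert-butyl-4-methoxyphenyl 6-isopropyl-4,5,7-trimethoxy-1-naphthoate | COc1cc(C(C)(C)C)c(OC(=O)c2ccc(OC)c3c(OC)c(C(C)C)c(OC)cc23)c(C(C)(C)C)c1
F2 | step 11 | 2,6-di-tert-butyl-4-methoxyphenyl (1R,2S)-1-[3-(tert-butyldimethylsilyloxy)propyl]-6-isopropyl-4,5,7-trimethoxy-2-(prop-1-en-2-yl)-1,2-dihydronaphthalene-1-carboxylate | C=C(C)[C@@H]1C=C(OC)c2c(OC)c(C(C)C)c(OC)cc2[C@@]1(C(=O)Oc3c(C(C)(C)C)cc(OC)cc3C(C)(C)C)CCCO[Si](C)(C)C(C)(C)C
F3 | step 11 | [(1R,2S)-1-[3-(tert-butyldimethylsilyloxy)propyl]-6-isopropyl-4,5,7-trimethoxy-2-(prop-1-en-2-yl)-1,2-dihydronaphthalen-1-yl]methanol | C=C(C)[C@@H]1C=C(OC)c2c(OC)c(C(C)C)c(OC)cc2[C@@]1(CO)CCCO[Si](C)(C)C(C)(C)C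
F4 | step 11 | (1R,2S)-1-[3-(tert-butyldimethylsilyloxy)propyl]-6-isopropyl-4,5,7-trimethoxy-2-(prop-1-en-2-yl)-1,2-dihydronaphthalene-1-carbaldehyde | C=C(C)[C@@H]1C=C(OC)c2c(OC)c(C(C)C)c(OC)cc2[C@@]1(C=O)CCCO[Si](C)(C)C(C)(C)C
F5 | step 13 | (3S,4R)-4-(1,3-dithiolan-2-yl)-4-(3-hydroxypropyl)-7-isopropyl-6,8-dimethoxy-3-(prop-1-en-2-yl)-3,4-dihydronaphthalen-1(2H)-one | C=C(C)[C@@H]1CC(=O)c2c(OC)c(C(C)C)c(OC)cc2[C@@]1(C3SCCS3)CCCO
F6 | step 17 | methyl 3-[(1S,2S)-5,7-dihydroxy-6-isopropyl-1-methyl-4-oxo-2-(prop-1-en-2-yl)-1,2,3,4-tetrahydronaphthalen-1-yl]propanoate | C=C(C)[C@@H]1CC(=O)c2c(O)c(C(C)C)c(O)cc2[C@@]1(C)CCC(=O)OC
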